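## The problem

The target is made of two carbocycles joined by one bond: ring A is a cyclopentane numbered C1 (quaternary, carrying a methyl group and ring B), C2 (CMe2), C3 (CHBr), C4 and C5, and ring B is a cyclohexane numbered C1' (tertiary carbinol), C2', C3', C4' (CMeCl), C5' (CHBr) and C6'. The C1–C1' bond links a quaternary carbon to a fully substituted carbinol carbon and, with C2, forms a row of three contiguous fully substituted carbons, so this region calls for strain-driven or intramolecular bond formation. There are five stereocentres in two sets, C1/C3 and C1'/C4'/C5'. C1 biases C3 only weakly and cannot tell the two arms of ring B apart, so C3 and the arm choice at C1' need reagent control, whereas C4' and C5' can be set from C1' because the bulky cyclopentyl group locks ring B in the chair with the C1' hydroxyl axial. In that chair the C4' chlorine and the C5' bromine are trans and both equatorial, with the chlorine cis to the hydroxyl; simple anti addition of the two halogens to a C4'=C5' alkene would favour the diaxial isomer, so the bromonium ion must be made on the face opposite to the hydroxyl and opened at C4'. The tertiary alcohol next to a quaternary carbon ionises and rearranges in acid, the tertiary chloride and both secondary bromides eliminate with base, the neopentylic C3 bromide rearranges if it ionises, and the vicinal bromochloride is lost to reducing metals. The feature that opens the route is the sequence C1 (quaternary), C2 (gem-dimethyl), C3 (heteroatom): it is what results when the fully substituted ring carbon of a 1-(prop-1-en-2-yl)cyclobutanol migrates to the protonated alkene carbon, the carbinol becoming the C3 ketone. Ring B, oxygenated at C1' and functionalised at the para-related C4', can pass through that step as a 4-methoxyphenyl group on the migrating carbon.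

## Retrosynthesis

**24 to 23.** The C4'–Cl bond is cut and the C5' bromine is returned to C4', which leads to cyclic sulfite 23. Direct halogen addition to alkenol 20 is rejected because the bromonium ion on the hydroxyl face is the one opened at C4' in the diaxial mode, which gives the wrong isomer. Exchange of a tertiary C4' hydroxyl is rejected because a β-bromo tertiary centre ionises slowly and would need acid that the C1' alcohol cannot bear. In 23 an axial C4' bromine is anti to an axial C5' oxygen, so only the required bromonium ion can form. The forward step must ionise a secondary sulfite ester with bromine participation and let chloride attack the tertiary end.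

**23 to 20.** The sulfite S–O bonds, the C4'–Br bond and the epoxide C–O bonds are cut in turn: 23 comes from diol 22, 22 from epoxide 21 and hydrogen bromide, and 21 from alkenol 20. Each forward step follows the inherent preference of the locked ring (hydroxyl-directed epoxidation, then diaxial opening at the tertiary carbon). The precursor 20 has a single stereocentre in ring B.

**20 to 17.** The C4'–CH3 bond is cut to enol triflate 18, which comes from the symmetrical ketone 17 by enolisation towards one arm. Methyl addition to the ketone and dehydration would neither choose an arm nor spare the C1' alcohol. The forward step asks a chiral base to distinguish two α-methylene groups that ring A is too remote to differentiate.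

**17 to 13.** The silyl ether, four C–H bonds and the C1'–O bond are removed in turn: 17 from hydroxy ketone 16, 16 from para-quinol 15, 15 from phenol 14, and 14 from anisole 13. Dearomatisation makes the C1' carbinol next to the quaternary C1 without any carbon nucleophile adding to a hindered ketone, and the C1–C1' bond is simply the aryl–carbon bond present from the start.

**13 to 11.** The C3–Br bond is cut with inversion to alcohol 12, and 12 comes from ketone 11. This is done while ring B is still an inert arene. The forward steps need a reagent-controlled reduction and an SN2 displacement at a neopentylic but five-membered-ring carbon.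

**11 to 10 (key disconnection).** The C1–C2 bond is cut, giving cyclobutanol 10. Building the C1/C2 pair by enolate alkylation or conjugate addition would be intermolecular bond formation at the most hindered site, whereas here strain release drives it. The precursor carries one stereocentre that matters, and the forward step needs the quaternary carbon, not the methylene, to migrate, with retention.

**10 to 8 and 9.** The carbinol–isopropenyl bond is cut to cyclobutanone 8 and Grignard reagent 9; the carbinol configuration is irrelevant.

**8 to 7.** One ring bond of the cyclobutanone is cut to vinylcyclopropanol 7. The forward ring expansion under chiral Brønsted acid catalysis creates the quaternary stereocentre, the only enantioselective event for ring A.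

**7 to 1, 2 and 3.** The carbinol–alkenyl bond is cut to the alkenyl Grignard reagent 5 (from bromide 2, made from ketone 1) and cyclopropanone 6, released in the flask from 3 by way of 4.

## Roads not taken

**Alternative 1:** Ring A is bought as (1R,3S)-camphoric acid A1, which holds C1, C2, C3 and the three methyl groups with C1 in the configuration of the target; ring B is cut at C1'–C2' and C1'–C6'.
- Forward key step: the C1 acyl group is attacked twice by the ketal-bearing bis-Grignard reagent A2, closing ring B as the tertiary alcohol A3.
- Merits: no enantioselective step is needed for C1, its configuration is certain, and ring A is bought in one piece.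
- Weak points: the acyl group sits on a quaternary carbon flanked by the gem-dimethyl carbon, so the first addition is slow and the second competes with enolisation and β-hydride reduction. The C3 carboxyl must be degraded to oxygen, and in A3 that oxygen lies on the face where bromine must end, so an SN2 bromination needs a prior inversion. Ring B arrives as a symmetrical ketal, so the arm selection and the whole halogenation endgame are still required.
- Comparison: this road is better in certainty of C1 and in the cost of ring A. The chosen plan sets against it a strain-driven intramolecular formation of the congested C1–C2 bond, a C3 ketone reducible to the epimer that the inversion needs, and C1' oxygenation by dearomatisation.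

**Alternative 2:** The C4'–Cl bond is replaced by a C4'–O bond to the C1' oxygen, which leads back to the same alkenol 20 used here.
- Forward key step: NBS converts 20 into the bridged bromoether A4. The hydroxyl can reach C4' only through a boat and only from its own face, so the bromonium ion is forced onto the opposite face and C5' receives bromine as in the target.
- Merits: it answers the central stereochemical question of ring B in one reliable cyclisation, and the way to 24 would be one step shorter than steps 14 to 17.
- Weak points: A4 must exchange its C4'–O bond for C4'–Cl with retention while the C1'–O bond survives. Both are tertiary ether bonds; the one that must break is deactivated by the β-bromine, and ionisation of the other puts a cation next to the quaternary C1, where a Wagner–Meerwein shift can follow. The Lewis acid needed also threatens the neopentylic C3 bromide.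
- Comparison: the first step of this road is more certain than any single step of the endgame chosen here, and it is shorter. The chosen plan sets against it that the same bromonium ion is generated from a sulfite ester at the secondary C5' with chloride as the only nucleophile, so no tertiary C–O bond has to be cleaved selectively and the last step runs without acid.

**Alternative 3:** The C1 methyl group is cut back to the methylene of a cyclopropane fused at C1–C5, and the cyclopropane to the alkene of cyclopentenol A5.
- Forward key step: Et2Zn/CH2I2 cyclopropanates that alkene on the face of the C3 hydroxyl (Simmons–Smith reaction) to give A6; later hydrogenolysis of the least substituted cyclopropane bond reveals the methyl group.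
- Merits: the relative configuration of C1 and C3 is fixed by intramolecular delivery and is the right one, with the hydroxyl trans to ring B, ready for bromination with inversion.
- Weak points: A5 must itself be made enantiomerically enriched, with a hindered alkene between the carbinol-bearing carbon and the gem-dimethyl carbon, which costs more steps than ketone 11. Cyclopropane hydrogenolysis needs platinum in acid, hard on the tertiary alcohol and the ketal, and must cleave only the C5–CH2 bond. Ring B is again a symmetrical ketal.
- Comparison: this road is better in the control of C3 relative to C1, which the chosen plan must obtain from the oxazaborolidine reduction of step 6. The chosen plan sets against it a shorter access to ring A, with C1 fixed by catalysis and the C1–C2 bond made in one step, and ring B carried as an arene.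

Key step: step 5

Assumption: the enantiomer of the squaramide catalyst that gives (S)-8 is chosen by trial. The antipode of the lithium amide that enolises 17 towards C5' is assigned by analogy (the sense recalled for the (R,R)-base on 4-tert-butylcyclohexanone, with the cyclopentyl group in the place of tert-butyl); if the analogy fails, the mirror-image reagent is used.

## Route

Step 1
Reactants: 1 1-(4-methoxyphenyl)ethan-1-one
Product: 2 1-(1-bromoethenyl)-4-methoxybenzene
Conditions: P(OPh)3, Br2, CH2Cl2, −60 °C; then 1, Et3N, −60 °C → reflux
Reagents that add atoms: bromine, BrBr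
Why: Ketone-to-vinyl-bromide conversion with the bromophosphonium reagent formed from triphenyl phosphite and bromine: the carbonyl oxygen is activated on phosphorus, bromide adds, and the amine removes HBr and the phosphate to give the 1-bromoalkene; the basic medium protects the acid-sensitive, electron-rich bromostyrene.

Step 2
Reactants: 2 1-(1-bromoethenyl)-4-methoxybenzene; 3 (1-ethoxycyclopropoxy)trimethylsilane
Product: 7 1-[1-(4-methoxyphenyl)ethenyl]cyclopropan-1-ol, via 1-ethoxycyclopropan-1-ol 4 (not isolated), via alkenylmagnesium bromide 5 (not isolated), via cyclopropanone 6 (not isolated)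
Conditions: 3, MeOH, rt, then evaporation; MeMgBr (1.0 equiv), THF, 0 °C; separately 2, Mg, THF, 35 °C; combine, THF, 0 °C → reflux; aq. NH4Cl
Reagents that add atoms: none
Why: Grignard addition to a cyclopropanone equivalent: methanolysis frees hemiketal 4, whose magnesium salt collapses on warming to cyclopropanone 6, and the alkenyl Grignard reagent 5 adds to this strained ketone faster than it oligomerises; the sacrificial methyl Grignard acts only as base, so one equivalent of 5 suffices.

Step 3
Reactants: 7 1-[1-(4-methoxyphenyl)ethenyl]cyclopropan-1-ol
Product: 8 (2S)-2-(4-methoxyphenyl)-2-methylcyclobutan-1-one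
Conditions: HCl (10 mol %), 3-{[3,5-bis(trifluoromethyl)phenyl]amino}-4-({3,3-dimethyl-1-oxo-1-[2-(phenanthren-9-yl)pyrrolidin-1-yl]butan-2-yl}amino)cyclobut-3-ene-1,2-dione (10 mol %; the unlike diastereomer, using the enantiomer that gives (S)-8), toluene, −60 °C
Reagents that add atoms: none
Why: Enantioselective protio-semipinacol ring expansion: protonation of the methylene carbon gives a benzylic cation held as an ion pair with chloride bound to the chiral hydrogen-bond donor, and a cyclopropane C–C bond migrates to one face of the cation as the carbinol becomes the ketone; this sets the quaternary stereocentre (the future C1) as S.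

Step 4
Reactants: 8 (2S)-2-(4-methoxyphenyl)-2-methylcyclobutan-1-one; 9 prop-1-en-2-ylmagnesium bromide
Product: 10 (2S)-2-(4-methoxyphenyl)-2-methyl-1-(prop-1-en-2-yl)cyclobutan-1-ol (both C1 epimers)
Conditions: THF, −78 → 0 °C; aq. NH4Cl
Reagents that add atoms: none
Why: Grignard 1,2-addition to a strained, highly electrophilic cyclobutanone, fast at low temperature; the new carbinol centre need not be controlled because it becomes the carbonyl carbon again in step 5.

Step 5
Reactants: 10 (2S)-2-(4-methoxyphenyl)-2-methyl-1-(prop-1-en-2-yl)cyclobutan-1-ol
Product: 11 (3S)-3-(4-methoxyphenyl)-2,2,3-trimethylcyclopentan-1-one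
Conditions: TsOH·H2O (20 mol %), toluene, 50 °C
Reagents that add atoms: none
Why: This is the acid-mediated semipinacol (1,2-alkyl shift) ring expansion of a 1-alkenylcyclobutanol, the known route from 1-(prop-1-en-2-yl)cyclobutanols to 2,2-dimethylcyclopentanones. Protonation of the 1,1-disubstituted alkene at its methylene carbon gives a tertiary cation on the carbon next to the carbinol. The ring bond from the carbinol carbon to the aryl-bearing quaternary carbon then shifts to the cationic carbon while the hydroxyl oxygen forms the carbonyl group, and loss of the O–H proton regenerates the acid. Ring A is thus closed not by an end-to-end cyclisation but by insertion of the exocyclic carbon into the four-membered ring (a four-to-five ring enlargement by a suprafacial 1,2-shift), which forms the C1–C2 bond, places the gem-dimethyl group at C2 and leaves the ketone at C3. No new stereocentre is formed; the migrating carbon keeps its configuration because the shift is suprafacial, so (S)-8 is carried into (S)-11, and either carbinol epimer of 10 gives the same ketone. The selectivity required is migration of the quaternary carbon in preference to the ring methylene, and the substrate secures it because the more substituted, aryl-bearing carbon carries positive charge better in the bridged transition state. Release of cyclobutane strain and formation of the carbonyl group make the step irreversible.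

Step 6
Reactants: 11 (3S)-3-(4-methoxyphenyl)-2,2,3-trimethylcyclopentan-1-one
Product: 12 (1R,3S)-3-(4-methoxyphenyl)-2,2,3-trimethylcyclopentan-1-ol
Conditions: (S)-2-methyl-CBS-oxazaborolidine [(3aS)-1-methyl-3,3-diphenyltetrahydro-1H,3H-pyrrolo[1,2-c][1,3,2]oxazaborole] (20 mol %), BH3·SMe2, THF, −20 °C; MeOH
Reagents that add atoms: none
Why: Corey–Bakshi–Shibata reduction: the ketone binds with the quaternary gem-dimethyl carbon as the large flank and the ring methylene as the small one, so the (S)-catalyst should deliver hydride to the face that gives the (1R)-alcohol, hydroxyl trans to the aryl group; reagent control is used because the quaternary stereocentre one carbon away biases the two faces only weakly.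

Step 7
Reactants: 12 (1R,3S)-3-(4-methoxyphenyl)-2,2,3-trimethylcyclopentan-1-ol
Product: 13 1-[(1S,3S)-3-bromo-1,2,2-trimethylcyclopentyl]-4-methoxybenzene
Conditions: PPh3, CBr4, toluene, 0 → 60 °C
Reagents that add atoms: tetrabromomethane, BrC(Br)(Br)Br
Why: Appel bromination: bromide displaces the alkoxyphosphonium group at C3 with inversion (SN2), which puts bromine cis to the aryl group as in the target; a five-membered ring accepts backside attack more readily than a six-membered one, and the non-ionising medium is chosen to suppress the Wagner–Meerwein shift open to a neopentylic cation.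

Step 8
Reactants: 13 1-[(1S,3S)-3-bromo-1,2,2-trimethylcyclopentyl]-4-methoxybenzene
Product: 14 4-[(1S,3S)-3-bromo-1,2,2-trimethylcyclopentyl]phenol
Conditions: BBr3, CH2Cl2, −78 → 0 °C; H2O
Reagents that add atoms: none
Why: Lewis acid cleavage of the aryl methyl ether (O–B complexation, bromide attack on the methyl group); the secondary alkyl bromide is inert at this temperature.

Step 9
Reactants: 14 4-[(1S,3S)-3-bromo-1,2,2-trimethylcyclopentyl]phenol
Product: 15 4-[(1R,3S)-3-bromo-1,2,2-trimethylcyclopentyl]-4-hydroxycyclohexa-2,5-dien-1-one
Conditions: PhI(OAc)2, MeCN/H2O (3:1), 0 °C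
Reagents that add atoms: water, O
Why: Oxidative dearomatisation of a para-alkylphenol to the para-quinol: the phenol is activated on trivalent iodine and water attacks the para carbon, creating the C1' carbinol next to the quaternary C1 without any addition to a hindered ketone; C1' is not yet stereogenic because its two ring arms are identical.

Step 10
Reactants: 15 4-[(1R,3S)-3-bromo-1,2,2-trimethylcyclopentyl]-4-hydroxycyclohexa-2,5-dien-1-one
Product: 16 4-[(1R,3S)-3-bromo-1,2,2-trimethylcyclopentyl]-4-hydroxycyclohexan-1-one
Conditions: H2 (1 atm), 5% Rh/Al2O3, EtOAc, rt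
Reagents that add atoms: none
Why: Heterogeneous hydrogenation of both enone double bonds; rhodium on alumina under neutral conditions is chosen because it saturates alkenes without hydrogenolysis of the tertiary allylic alcohol (which would rearomatise the ring) or of the C–Br bond.

Step 11
Reactants: 16 4-[(1R,3S)-3-bromo-1,2,2-trimethylcyclopentyl]-4-hydroxycyclohexan-1-one
Product: 17 4-[(1R,3S)-3-bromo-1,2,2-trimethylcyclopentyl]-4-[(trimethylsilyl)oxy]cyclohexan-1-one
Conditions: 1-(trimethylsilyl)imidazole, CH2Cl2, rt
Reagents that add atoms: 1-(trimethylsilyl)imidazole, C[Si](C)(C)n1ccnc1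
Why: Silylation of a hindered tertiary alcohol with a neutral, powerful silyl donor that does not enolise the ketone; the ether keeps an alkoxide out of the lithium amide aggregate of step 12.

Step 12
Reactants: 17 4-[(1R,3S)-3-bromo-1,2,2-trimethylcyclopentyl]-4-[(trimethylsilyl)oxy]cyclohexan-1-one
Product: 18 (4R)-4-[(1R,3S)-3-bromo-1,2,2-trimethylcyclopentyl]-4-[(trimethylsilyl)oxy]cyclohex-1-en-1-yl trifluoromethanesulfonate
Conditions: (R,R)-bis(1-phenylethyl)amine·HCl, n-BuLi (2 equiv), THF, −78 °C; add 17; then N-(5-chloropyridin-2-yl)triflimide, −78 °C
Reagents that add atoms: N-(5-chloropyridin-2-yl)-1,1,1-trifluoro-N-(trifluoromethylsulfonyl)methanesulfonamide, FC(F)(F)S(=O)(=O)N(c1ccc(Cl)cn1)S(=O)(=O)C(F)(F)F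
Why: Desymmetrising deprotonation with a chiral lithium amide (lithium chloride present from the amine salt) followed by O-sulfonylation of the kinetic enolate: the base removes an axial α-hydrogen from one of the two α-methylene groups, which makes C1' a stereocentre (R) by fixing the arm that carries the double bond; ring A is too remote to make this choice, so the antipode of the base makes it.

Step 13
Reactants: 18 (4R)-4-[(1R,3S)-3-bromo-1,2,2-trimethylcyclopentyl]-4-[(trimethylsilyl)oxy]cyclohex-1-en-1-yl trifluoromethanesulfonate
Product: 20 (1R)-1-[(1R,3S)-3-bromo-1,2,2-trimethylcyclopentyl]-4-methylcyclohex-3-en-1-ol, via silyl ether 19 (not isolated)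
Conditions: MeZnCl, Pd(PPh3)4 (5 mol %), THF, 40 °C; then Bu4NF, THF, 0 °C
Reagents that add atoms: methylzinc chloride, C[Zn]Cl
Why: Negishi coupling of an alkenyl triflate: zerovalent palladium inserts into the alkenyl C–O bond but not into the unactivated, hindered secondary C–Br bond, and transmetalation from zinc and reductive elimination install the C4' methyl group; fluoride then frees the C1' hydroxyl, which step 14 needs as a directing group.

Step 14
Reactants: 20 (1R)-1-[(1R,3S)-3-bromo-1,2,2-trimethylcyclopentyl]-4-methylcyclohex-3-en-1-ol
Product: 21 (1R,3R,6S)-3-[(1R,3S)-3-bromo-1,2,2-trimethylcyclopentyl]-6-methyl-7-oxabicyclo[4.1.0]heptan-3-ol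
Conditions: VO(acac)2 (3 mol %), t-BuOOH, CH2Cl2, 0 °C → rt
Reagents that add atoms: tert-butyl hydroperoxide, CC(C)(C)OO
Why: Hydroxyl-directed epoxidation of a homoallylic alcohol: the axial C1' hydroxyl binds vanadium and the coordinated peroxide reaches the C4'=C5' bond only on the hydroxyl face, so the epoxide oxygen is set cis to the hydroxyl at both C4' and C5'.

Step 15
Reactants: 21 (1R,3R,6S)-3-[(1R,3S)-3-bromo-1,2,2-trimethylcyclopentyl]-6-methyl-7-oxabicyclo[4.1.0]heptan-3-ol
Product: 22 (1R,3R,4R)-4-bromo-1-[(1R,3S)-3-bromo-1,2,2-trimethylcyclopentyl]-4-methylcyclohexane-1,3-diol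
Conditions: 48% aq. HBr (1.1 equiv), Et2O, −20 °C
Reagents that add atoms: hydrogen bromide, Br
Why: Acid-mediated epoxide opening by bromide with inversion at the tertiary C4': Markovnikov regiochemistry and trans-diaxial (Fürst–Plattner) opening coincide here, giving axial bromine at C4' anti to an axial C5' hydroxyl that lies syn to the C1' hydroxyl; low temperature and one equivalent of acid spare the tertiary alcohol.

Step 16
Reactants: 22 (1R,3R,4R)-4-bromo-1-[(1R,3S)-3-bromo-1,2,2-trimethylcyclopentyl]-4-methylcyclohexane-1,3-diol
Product: 23 (1R,5R,6R)-6-bromo-1-[(1R,3S)-3-bromo-1,2,2-trimethylcyclopentyl]-6-methyl-2,4-dioxa-3-thiabicyclo[3.3.1]nonane 3-oxide (sulfur configuration not defined)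
Conditions: SOCl2 (1.05 equiv), pyridine, CH2Cl2, −20 → 0 °C
Reagents that add atoms: thionyl chloride, O=S(Cl)Cl
Why: Cyclic sulfite formation from a 1,3-diol: the two syn-axial hydroxyls close the six-membered sulfite readily; the bridge turns the C5' oxygen into a leaving group, masks the C1' oxygen as a non-nucleophilic ester and covers C5' on the oxygen face.

Step 17
Reactants: 23 (1R,5R,6R)-6-bromo-1-[(1R,3S)-3-bromo-1,2,2-trimethylcyclopentyl]-6-methyl-2,4-dioxa-3-thiabicyclo[3.3.1]nonane 3-oxide
Product: 24 (1R,3S,4S)-3-bromo-1-[(1R,3S)-3-bromo-1,2,2-trimethylcyclopentyl]-4-chloro-4-methylcyclohexan-1-ol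
Conditions: Bu4NCl (5 equiv), MeCN, 50 °C; then aq. NaHCO3
Reagents that add atoms: tetrabutylammonium chloride, CCCC[N+](CCCC)(CCCC)CCCC.[Cl-]
Why: Substitution with neighbouring-bromine participation and 1,2-bromine shift: the axial C4'–Br bond is anti-periplanar to the C5'–O bond, so departure of the sulfite oxygen gives a bromonium ion on the face opposite to the oxygens, and chloride opens it at the tertiary, more cationic C4' from the oxygen face (C5' being shielded by the tethered sulfite), leaving bromine on C5'; both centres are inverted, which sets chlorine cis and bromine trans to the C1' hydroxyl (trans-diequatorial in the chair), and the sulfite monoester left on C1' loses SO2 on aqueous work-up.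

## Compound list

1 | 1-(4-methoxyphenyl)ethan-1-one | CC(=O)c1ccc(OC)cc1 | starting material
2 | 1-(1-bromoethenyl)-4-methoxybenzene | C=C(Br)c1ccc(OC)cc1 | intermediate
3 | (1-ethoxycyclopropoxy)trimethylsilane | CCOC1(CC1)O[Si](C)(C)C | starting material
4 | 1-ethoxycyclopropan-1-ol | CCOC1(O)CC1 | intermediate (not isolated)
5 | [1-(4-methoxyphenyl)ethenyl]magnesium bromide | C=C([Mg]Br)c1ccc(OC)cc1 | intermediate (not isolated)
6 | cyclopropanone | O=C1CC1 | intermediate (not isolated)
7 | 1-[1-(4-methoxyphenyl)ethenyl]cyclopropan-1-ol | C=C(c1ccc(OC)cc1)C1(O)CC1 | intermediate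
8 | (2S)-2-(4-methoxyphenyl)-2-methylcyclobutan-1-one | O=C1CC[C@@]1(C)c1ccc(OC)cc1 | intermediate
9 | prop-1-en-2-ylmagnesium bromide | CC(=C)[Mg]Br | starting material
10 | (2S)-2-(4-methoxyphenyl)-2-methyl-1-(prop-1-en-2-yl)cyclobutan-1-ol (both C1 epimers) | C=C(C)C1(O)CC[C@@]1(C)c1ccc(OC)cc1 | intermediate
11 | (3S)-3-(4-methoxyphenyl)-2,2,3-trimethylcyclopentan-1-one | CC1(C)C(=O)CC[C@@]1(C)c1ccc(OC)cc1 | intermediate
12 | (1R,3S)-3-(4-methoxyphenyl)-2,2,3-trimethylcyclopentan-1-ol | CC1(C)[C@H](O)CC[C@@]1(C)c1ccc(OC)cc1 | intermediate
13 | 1-[(1S,3S)-3-bromo-1,2,2-trimethylcyclopentyl]-4-methoxybenzene | CC1(C)[C@@H](Br)CC[C@@]1(C)c1ccc(OC)cc1 | intermediate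
14 | 4-[(1S,3S)-3-bromo-1,2,2-trimethylcyclopentyl]phenol | CC1(C)[C@@H](Br)CC[C@@]1(C)c1ccc(O)cc1 | intermediate
15 | 4-[(1R,3S)-3-bromo-1,2,2-trimethylcyclopentyl]-4-hydroxycyclohexa-2,5-dien-1-one | CC1(C)[C@@H](Br)CC[C@@]1(C)C1(O)C=CC(=O)C=C1 | intermediate
16 | 4-[(1R,3S)-3-bromo-1,2,2-trimethylcyclopentyl]-4-hydroxycyclohexan-1-one | CC1(C)[C@@H](Br)CC[C@@]1(C)C1(O)CCC(=O)CC1 | intermediate
17 | 4-[(1R,3S)-3-bromo-1,2,2-trimethylcyclopentyl]-4-[(trimethylsilyl)oxy]cyclohexan-1-one | CC1(C)[C@@H](Br)CC[C@@]1(C)C1(O[Si](C)(C)C)CCC(=O)CC1 | intermediate
18 | (4R)-4-[(1R,3S)-3-bromo-1,2,2-trimethylcyclopentyl]-4-[(trimethylsilyl)oxy]cyclohex-1-en-1-yl trifluoromethanesulfonate | CC1(C)[C@@H](Br)CC[C@@]1(C)[C@@]1(O[Si](C)(C)C)CCC(OS(=O)(=O)C(F)(F)F)=CC1 | intermediate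
19 | {[(1R)-1-[(1R,3S)-3-bromo-1,2,2-trimethylcyclopentyl]-4-methylcyclohex-3-en-1-yl]oxy}trimethylsilane | CC1(C)[C@@H](Br)CC[C@@]1(C)[C@@]1(O[Si](C)(C)C)CCC(C)=CC1 | intermediate (not isolated)
20 | (1R)-1-[(1R,3S)-3-bromo-1,2,2-trimethylcyclopentyl]-4-methylcyclohex-3-en-1-ol | CC1(C)[C@@H](Br)CC[C@@]1(C)[C@@]1(O)CCC(C)=CC1 | intermediate
21 | (1R,3R,6S)-3-[(1R,3S)-3-bromo-1,2,2-trimethylcyclopentyl]-6-methyl-7-oxabicyclo[4.1.0]heptan-3-ol | CC1(C)[C@@H](Br)CC[C@@]1(C)[C@@]1(O)CC[C@]2(C)O[C@@H]2C1 | intermediate
22 | (1R,3R,4R)-4-bromo-1-[(1R,3S)-3-bromo-1,2,2-trimethylcyclopentyl]-4-methylcyclohexane-1,3-diol | CC1(C)[C@@H](Br)CC[C@@]1(C)[C@@]1(O)CC[C@@](C)(Br)[C@H](O)C1 | intermediate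
23 | (1R,5R,6R)-6-bromo-1-[(1R,3S)-3-bromo-1,2,2-trimethylcyclopentyl]-6-methyl-2,4-dioxa-3-thiabicyclo[3.3.1]nonane 3-oxide (sulfur configuration not defined) | CC1(C)[C@@H](Br)CC[C@@]1(C)[C@@]1(O2)CC[C@@](C)(Br)[C@H](OS2=O)C1 | intermediate
24 | (1R,3S,4S)-3-bromo-1-[(1R,3S)-3-bromo-1,2,2-trimethylcyclopentyl]-4-chloro-4-methylcyclohexan-1-ol | CC1(C)[C@@H](Br)CC[C@@]1(C)[C@@]1(O)CC[C@](C)(Cl)[C@@H](Br)C1 | target

## Step count and least certain steps

Total: 17 steps. Longest linear sequence: 17 steps (1 to 24); 3 and 9 are purchased partners.

**Step 5 (key step).** The bond from the migrating quaternary carbon to the carbinol carbon may break ahead of the new bond, because the 4-methoxyphenyl group stabilises a ring-opened benzylic cation and the cyclobutane strain favours cleavage. Reclosure on either face would erode the enantiomeric purity of C1, and the exposed cation could also be intercepted by the arene. Fallback: starting from 10, the shift is triggered by a bromonium ion instead of a proton (NBS, i-PrOH/CH2Cl2, −40 °C), where migration is anti to the bromine and concerted. This should give 2-(bromomethyl)-3-(4-methoxyphenyl)-2,3-dimethylcyclopentan-1-one F1 as a mixture at C2. Radical debromination (Bu3SnH in high concentration so that hydrogen transfer outruns Dowd–Beckwith ring enlargement, AIBN, benzene, 80 °C) turns the bromomethyl group into the second methyl group and returns to 11.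

**Step 17.** The sulfite ester may not ionise below the temperature at which the tertiary bromide eliminates, or chloride may attack sulfur instead of carbon. Fallback: starting from 23, oxidation (RuCl3 cat., NaIO4, MeCN/H2O/EtOAc, 0 °C) gives the far more reactive cyclic sulfate F2. Bu4NCl in THF at room temperature should open it through the same bromonium ion to the tetrabutylammonium sulfate monoester F3. Hydrolysis with catalytic H2SO4 and one equivalent of water in THF returns to 24; this last operation is the price of the fallback, since it exposes the C1' centre to acid.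

**Step 12.** Discrimination between the two α-methylene groups may be poor, because the axial silyloxy group lies syn to both axial α-hydrogens and may disturb the approach of the base; enolate equilibration before trapping would add to the loss. Fallback: starting from 15, the arms are told apart by copper hydride conjugate reduction (Cu(OAc)2, 1,2-bis[(2S,5S)-2,5-diphenylphospholan-1-yl]ethane or its antipode, (EtO)2MeSiH, then fluoride work-up), which leaves the C5'=C6' enone and gives (4R)-4-[(1R,3S)-3-bromo-1,2,2-trimethylcyclopentyl]-4-hydroxycyclohex-2-en-1-one F4. Conjugate hydride addition (LiBH(s-Bu)3, THF, −78 °C) and trapping of the regiodefined enolate with N-(5-chloropyridin-2-yl)triflimide gives (4R)-4-[(1R,3S)-3-bromo-1,2,2-trimethylcyclopentyl]-4-hydroxycyclohex-1-en-1-yl trifluoromethanesulfonate F5. Coupling with MeZnCl and Pd(PPh3)4 returns to 20.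

**Step 9.** Attack of water at the para carbon is slowed by the neighbouring quaternary C1, so the activated phenol may be diverted to ortho attack or oligomerisation. Fallback: starting from 14, singlet oxygen generated in the flask (KHSO5 as its triple salt, NaHCO3, MeCN/H2O) adds across the phenol ring and should give 4-[(1R,3S)-3-bromo-1,2,2-trimethylcyclopentyl]-4-hydroperoxycyclohexa-2,5-dien-1-one F6. Reduction with Me2S returns to 15.

**Step 7.** Displacement at the neopentylic C3 may be too slow, so that the alkoxyphosphonium salt eliminates to the cyclopentene or ionises with a methyl shift. Fallback: starting from 12, activation and displacement are separated. ClCH2SO2Cl and pyridine give the small, highly activated ester (1R,3S)-3-(4-methoxyphenyl)-2,2,3-trimethylcyclopentyl chloromethanesulfonate F7. LiBr in DMF at 40 °C displaces it with inversion and returns to 13.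

## Further compounds

F1 | step 5 | (3S)-2-(bromomethyl)-3-(4-methoxyphenyl)-2,3-dimethylcyclopentan-1-one (both C2 epimers) | CC1(CBr)C(=O)CC[C@@]1(C)c1ccc(OC)cc1
F2 | step 17 | (1R,5R,6R)-6-bromo-1-[(1R,3S)-3-bromo-1,2,2-trimethylcyclopentyl]-6-methyl-2,4-dioxa-3-thiabicyclo[3.3.1]nonane 3,3-dioxide | CC1(C)[C@@H](Br)CC[C@@]1(C)[C@@]1(O2)CC[C@@](C)(Br)[C@H](OS2(=O)=O)C1
F3 | step 17 | tetrabutylammonium (1R,3S,4S)-3-bromo-1-[(1R,3S)-3-bromo-1,2,2-trimethylcyclopentyl]-4-chloro-4-methylcyclohexyl sulfate | CC1(C)[C@@H](Br)CC[C@@]1(C)[C@@]1(OS(=O)(=O)[O-])CC[C@](C)(Cl)[C@@H](Br)C1.CCCC[N+](CCCC)(CCCC)CCCC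
F4 | step 12 | (4R)-4-[(1R,3S)-3-bromo-1,2,2-trimethylcyclopentyl]-4-hydroxycyclohex-2-en-1-one | CC1(C)[C@@H](Br)CC[C@@]1(C)[C@@]1(O)CCC(=O)C=C1
F5 | step 12 | (4R)-4-[(1R,3S)-3-bromo-1,2,2-trimethylcyclopentyl]-4-hydroxycyclohex-1-en-1-yl trifluoromethanesulfonate | CC1(C)[C@@H](Br)CC[C@@]1(C)[C@@]1(O)CCC(OS(=O)(=O)C(F)(F)F)=CC1
F6 | step 9 | 4-[(1R,3S)-3-bromo-1,2,2-trimethylcyclopentyl]-4-hydroperoxycyclohexa-2,5-dien-1-one | CC1(C)[C@@H](Br)CC[C@@]1(C)C1(OO)C=CC(=O)C=C1
F7 | step 7 | (1R,3S)-3-(4-methoxyphenyl)-2,2,3-trimethylcyclopentyl chloromethanesulfonate | CC1(C)[C@H](OS(=O)(=O)CCl)CC[C@@]1(C)c1ccc(OC)cc1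
A1 | alternative 1 | (1R,3S)-1,2,2-trimethylcyclopentane-1,3-dicarboxylic acid (camphoric acid) | CC1(C)[C@@H](C(O)=O)CC[C@@]1(C)C(O)=O
A2 | alternative 1 | 2,2-bis[2-(bromomagnesio)ethyl]-1,3-dioxolane | Br[Mg]CCC1(CC[Mg]Br)OCCO1
A3 | alternative 1 | 8-[(1R,3S)-3-(tert-butyldimethylsilyloxy)-1,2,2-trimethylcyclopentyl]-1,4-dioxaspiro[4.5]decan-8-ol | CC1(C)[C@@H](O[Si](C)(C)C(C)(C)C)CC[C@@]1(C)C1(O)CCC2(CC1)OCCO2
A4 | alternative 2 | (1S,2S,4R)-2-bromo-4-[(1R,3S)-3-bromo-1,2,2-trimethylcyclopentyl]-1-methyl-7-oxabicyclo[2.2.1]heptane | CC1(C)[C@@H](Br)CC[C@@]1(C)[C@@]1(O2)CC[C@@]2(C)[C@@H](Br)C1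
A5 | alternative 3 | 8-[(4R)-4-hydroxy-5,5-dimethylcyclopent-1-en-1-yl]-1,4-dioxaspiro[4.5]decan-8-ol | CC1(C)[C@H](O)CC=C1C1(O)CCC2(CC1)OCCO2
A6 | alternative 3 | 8-[(1R,3R,5S)-3-hydroxy-2,2-dimethylbicyclo[3.1.0]hexan-1-yl]-1,4-dioxaspiro[4.5]decan-8-ol | CC1(C)[C@H](O)C[C@@H]2C[C@]12C1(O)CCC3(CC1)OCCO3
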